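The readings come from a simulation for substances that don't exist, and the scatter is random.

The south run is your guide to this repeat, but it stops early. Its readings still climb from 41.3% to 47.3% at the last step.

- south (time / min: complex with one exchanged / %): 5.00: 5.5; 15.0: 17.0; 25.0: 24.2; 40.0: 32.8; 60.0: 41.3; 80.0: 47.3

(scatter of a reading: 0.5 percentage points)

| setting | south | Saturday's | Sunday's |
|---|---|---|---|
| starting complex | 46 mM | 42 mM | 15 mM |
| incoming ligand | 54.6 mM | 54.6 mM | 150 mM |
| remark | run made earlier |  |  |
| time |  | 6.0 h | 25 h |

- which one finishes higher in amount of complex with one exchanged, in percent of the starting complex charged ("neither" within 2 percentage points) (Saturday's / Sunday's / neither)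
- amount of complex with one exchanged at the end, in percent of the starting complex charged, Saturday's
- amount of complex with one exchanged at the end, in percent of the starting complex charged, Sunday's

- the analysis behind the earlier runs scatters by 0.5 percentage points, standard deviation
- no earlier run changes the charge of incoming ligand; that part of a forecast is a guess

Read the 17.0% at 15.0 min as starting complex lost, with incoming ligand held at its charge (the pseudo-first-order view). That gives a reading of 0.930 h for the half-time of the starting complex at 54.6 mM, and it shortens in proportion as the ligand charge rises. This is my own reckoning, and the ligand dependence is a guess.

The south readings span 1.43 half-times. Saturday's runs 6.45 of them. Sunday's half-time is 0.339 h, so it runs 73.9.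

From above, the ceiling is the complex converted: 98.9% on Saturday's and 100% on Sunday's. From below, the readings give no floor, since they show nothing of the product beyond 1.43 half-times. So my bracket runs from zero to those ceilings, and I name no winner.

The forecast sits inside it, with 61% and 90%, and picks Sunday's: “Both new runs should therefore reach equilibrium”.

The flasks give 48.4% on Saturday's and 0.116% on Sunday's, so Saturday's finishes higher.

    starting complex + incoming ligand → leaving ligand + complex with one exchanged (k = 14.0 M⁻¹ h⁻¹)
    complex with one exchanged + incoming ligand → leaving ligand + complex with two exchanged (k = 1.47 M⁻¹ h⁻¹)
    complex with two exchanged + incoming ligand → leaving ligand + complex with three exchanged (k = 13.1 M⁻¹ h⁻¹)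
    leaving ligand + complex with one exchanged → side product (k = 3.60 M⁻¹ h⁻¹)

Watch the complex with one exchanged well past the south window: on Saturday's it stands at 57.0% after 3.00 h and at 48.4% after 6.00 h. Take the neighbour, which is Sunday's with 60 mM of incoming ligand. Its half-time is 0.846 h, so it runs 29.5 half-times, fewer than Sunday's 73.9. Sunday's ends with 69.7% complex with three exchanged and 30.2% side product. The neighbour ends with 44.7% complex with three exchanged, 48.7% side product and 5.74% complex with one exchanged.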